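The data come from a simulation for an exercise, noise included.

Friday's run and Monday's run were what I had to go on when I tried to say how south-west and south would split their substrate between target and uncatalysed product.

in all of them: catalyst 0.50 mM; temperature 25 °C

|  | substrate | reagent | remark | time |
|---|---|---|---|---|
| Friday's | 10 mM | 8 mM | run made earlier |  |
| Monday's | 10 mM | 24 mM | run made earlier |  |
| south-west | 6.0 mM | 12.0 mM |  | 60 h |
| south | 10 mM | 12.0 mM |  | 40 h |

| run | time / h | target / % | uncatalysed product / % | substrate / % |
|---|---|---|---|---|
| Friday's | 3.00 | 67 | 5 | 33 |
| Friday's | 8.00 | 78 | 0 | 21 |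
| Friday's | 15.0 | 78 | 0 | 23 |
| Friday's | 25.0 | 76 | 2 | 20 |
| Monday's | 2.00 | 96 | 2 | 0 |
| Monday's | 4.00 | 97 | 5 | 1 |
| Monday's | 10.0 | 98 | 1 | 0 |
| Monday's | 25.0 | 95 | 0 | 0 |

(scatter of a reading: 2 percentage points)

* which one finishes higher in share of target in all that became target or uncatalysed product ("neither" within 2 percentage points) (south-west / south / neither)
* share of target in all that became target or uncatalysed product, south-west
* share of target in all that became target or uncatalysed product, south

- candidate steps: substrate + reagent + catalyst -> target + catalyst; substrate + reagent -> uncatalysed product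

I kept a ledger. On Friday [reagent] = 8 mM stood against [substrate] = 10 mM, so reagent was the limiting reagent. Target stopped rising by 8.00 h at 78 % of the substrate, which put 7.80 mM of reagent in the target entry and left 0.200 mM for the other entry. A single reading scatters by 2 percentage points, so no single row could show that small entry. I therefore summed the rows. Friday gave 2.34 % and Monday, with [reagent] = 24 mM, gave 2.07 %. Together they gave 2.19 % for the leak, the uncatalysed product made per target made, which is the inverse of the selectivity factor.

South-west and south hold the same [catalyst] = 0.50 mM as those runs, and their substrate, 6.0 mM and 10 mM, is below [reagent] = 12.0 mM. Substrate is therefore the charge that closes their books, with reagent over by 6.00 mM and 2.00 mM. Their times, 60 h and 40 h, are longer than Friday's 8.00 h. The fraction that stays target after the leak is one over one plus the leak, 97.9 %, the same for both flasks by my reckoning.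

The forecast gave 98 % for south-west (96 % to 99.5 %), 98 % for south (96 % to 99.5 %), and neither: “Their shares should therefore match, so neither is higher.”

South-west gave 98.1 % and south 97.7 %, so the answer was neither, with a gap of 0.40 points under the margin of 2 points.

    substrate + reagent + catalyst → target + catalyst, rate k1*[substrate]*[reagent]*[catalyst]/(1 + ([substrate]/sat1)) (6.20 mM, k = 4.50 × 10⁵ M⁻² h⁻¹, Ea = 40.0 kJ mol⁻¹)
    substrate + reagent → uncatalysed product (k = 3.00 M⁻¹ h⁻¹, Ea = 56.0 kJ mol⁻¹)
    (constants at 25 °C)

Uncatalysed product ended at 1.94 % in south-west and 2.35 % in south. For the forecast's neither to fail, the leak would have to part between the flasks until the gap passed 2 points. Catalyst stands in the target step, so for south with [catalyst] cut to 0.12 mM I scaled the leak to 9.12 %, which gave a share of 91.6 %. That flask ended at 90.9 %, 7.2 points below south-west.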